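**Plan**

- Numbering used: lactone ring O1, C2(=O), C3, C4, C5, C6; side chain C1'–C15' counted from the ring.
- Retrosynthesis: the C2 carbonyl is taken back to a cyclic methyl acetal. The dihydropyran ring is then opened at C5–C6 and O1–C2 with loss of the C3=C4 π bond. The chain is cut at C3'–C4' and C4'–C5' (dithiane linchpin), and the two resulting epoxides at C7'–C8' and C1'–C6.
- Enabling feature: the six-membered ring O1–C2–C3=C4–C5–C6 with its endocyclic cis alkene is the oxidised form of a hetero-Diels–Alder adduct of an aldehyde (C6=O1) and a 1-oxygenated butadiene (C2–C5).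
- Forward: two epoxides from (R)-epichlorohydrin, three-component dithiane coupling to the C7'–C6 chain, ketone, syn reduction, acetonide, ozonolysis. The only ring of the target is then closed by the cycloaddition, oxidised to the lactone and deprotected.
- Stereochemistry: C6' and C2' from (R)-epichlorohydrin; C4' by hydroxyl-directed syn reduction; C6 by the chiral chromium catalyst.

Key step: step 8

Assumption: the (1S,2R)-aminoindanol-derived chromium complex is taken to give the 6S adduct, by analogy with its antipode's reported sense with silyloxyacetaldehyde (recalled from the literature, not re-derived); if the sense is opposite, the antipodal catalyst is used.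

**Step 1**
Reactants: 1 (R)-epichlorohydrin; 2 octylmagnesium bromide
Product: 4 (R)-2-nonyloxirane, via (R)-1-chloroundecan-2-ol 3 (not isolated)
Conditions: CuI (10 mol %), THF, −40 to 0 °C; then powdered NaOH, H2O, rt
Reagents that add atoms: none
Why: Copper-catalysed Grignard opening of the epoxide at its CH2 carbon followed by Williamson closure onto the chloromethyl carbon leaves the stereocentre untouched, so R in 1 becomes R in 4.

**Step 2**
Reactants: 1 (R)-epichlorohydrin; 5 vinylmagnesium bromide
Product: 7 (R)-2-allyloxirane, via (R)-1-chloropent-4-en-2-ol 6 (not isolated)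
Conditions: CuI (10 mol %), THF, −78 to −40 °C; then powdered NaOH, H2O, rt; careful distillation (volatile)
Reagents that add atoms: none
Why: Same copper-catalysed epoxide opening and Williamson closure as in step 1, with the stereocentre of 1 carried over unchanged.

**Step 3**
Reactants: 8 2-(tert-butyldimethylsilyl)-1,3-dithiane; 4 (R)-2-nonyloxirane; 7 (R)-2-allyloxirane
Product: 12 (2R)-1-{2-[(2R)-2-(tert-butyldimethylsilyloxy)undecyl]-1,3-dithian-2-yl}pent-4-en-2-ol, via 2-lithio-2-silyl-1,3-dithiane 9 (not isolated), via lithium alkoxide 10 (not isolated), via Brook-shifted 2-lithiodithiane 11 (not isolated)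
Conditions: t-BuLi, Et2O, −78 to −45 °C; 4, −78 to −25 °C; then 7, HMPA, THF, −78 to 0 °C; H2O
Reagents that add atoms: none
Why: Anion-relay linchpin coupling (Smith–Tietze): lithiated 8 opens 4 at CH2, HMPA triggers the 1,4-Brook silyl shift to the new alkoxide, and the regenerated dithiane anion opens 7 at CH2, so both carbinol centres come unchanged from the epoxides.

**Step 4**
Reactants: 12 dithiane alcohol
Product: 13 (4R,8R)-8-(tert-butyldimethylsilyloxy)-4-hydroxyheptadec-1-en-6-one
Conditions: PhI(OCOCF3)2, MeCN/H2O (9:1), 0 °C, 10 min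
Reagents that add atoms: water O
Why: Oxidative dithiane hydrolysis with [bis(trifluoroacetoxy)iodo]benzene (Stork conditions) is fast at 0 °C and should spare the silyl ether, the free alcohol and the terminal alkene.

**Step 5**
Reactants: 13 β-hydroxy ketone
Product: 15 (4R,6R,8R)-8-(tert-butyldimethylsilyloxy)heptadec-1-ene-4,6-diol, via diethylboron chelate 14 (not isolated)
Conditions: Et2BOMe, THF/MeOH (4:1), −78 °C; NaBH4, −78 °C; then MeOH, repeated evaporation
Reagents that add atoms: none
Why: Narasaka–Prasad reduction: external hydride attacks the six-membered boron chelate axially to give the 1,3-syn diol, so the new centre (C6 of 15, C4' of the target) is set by the adjacent carbinol.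

**Step 6**
Reactants: 15 syn-diol
Product: 16 (4R,6R)-4-allyl-6-[(2R)-2-(tert-butyldimethylsilyloxy)undecyl]-2,2-dimethyl-1,3-dioxane
Conditions: 2,2-dimethoxypropane, PPTS (cat.), CH2Cl2, rt
Reagents that add atoms: 2,2-dimethoxypropane COC(C)(C)OC
Why: Acid-catalysed transketalisation should convert the syn-1,3-diol into the chair acetonide without touching the secondary silyl ether.

**Step 7**
Reactants: 16 acetonide alkene
Product: 18 2-{(4S,6R)-6-[(2R)-2-(tert-butyldimethylsilyloxy)undecyl]-2,2-dimethyl-1,3-dioxan-4-yl}acetaldehyde, via ozonide 17 (not isolated)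
Conditions: O3, CH2Cl2, −78 °C; then PPh3, −78 °C to rt; used at once
Reagents that add atoms: ozone [O-][O+]=O
Why: Ozonolysis with reductive work-up cleaves only the terminal alkene; the ketal and silyl ether are inert and no stereocentre is involved.

**Step 8**
Reactants: 18 aldehyde; 19 (E)-1-methoxybuta-1,3-diene
Product: 20 (2R,6S)-6-({(4R,6R)-6-[(2R)-2-(tert-butyldimethylsilyloxy)undecyl]-2,2-dimethyl-1,3-dioxan-4-yl}methyl)-2-methoxy-5,6-dihydro-2H-pyran
Conditions: CrCl(L) (5 mol %; trivalent chromium, L = dianion of the Schiff base from 3-(1-adamantyl)-2-hydroxy-5-methylbenzaldehyde and (1S,2R)-1-aminoindan-2-ol), 4 Å MS, minimal TBME, rt, 24–48 h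
Reagents that add atoms: none
Why: The aldehyde bound to the Lewis-acidic trivalent chromium centre should undergo a concerted, asynchronous hetero-Diels–Alder reaction with s-cis diene 19, forming the C5–C6 bond and turning the diene's central C3–C4 bond into the ring C3=C4 double bond while O1–C2 closes in the same event. The closest known reaction type is the Jacobsen hetero-Diels–Alder reaction of 1-methoxybutadiene with α-unbranched aliphatic aldehydes under this class of tridentate Schiff-base CrCl complexes. The dihydropyran ring closes by [4+2] cycloaddition (4π unit C2–C5, 2π unit C6=O1), so the C3=C4 alkene is necessarily cis within the ring. C6 is set by the catalyst, which shields one face of the bound carbonyl (6S, anti to the neighbouring dioxane carbinol carbon), and C2 by the endo transition state (cis-2,6; this centre is oxidised away in step 9). The step needs catalyst-controlled facial selectivity over the resident β-stereocentre and the regiochemistry that joins the methoxy-bearing carbon to oxygen. The first should be secured by the strong reagent control of this catalyst class with the β-oxygen held in a non-chelating acetonide, the second by the polarisation of the 1-oxygenated diene.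

**Step 9**
Reactants: 20 methyl acetal
Product: 22 (6S)-6-({(4S,6R)-6-[(2R)-2-(tert-butyldimethylsilyloxy)undecyl]-2,2-dimethyl-1,3-dioxan-4-yl}methyl)-5,6-dihydro-2H-pyran-2-one, via lactol 21 (not isolated)
Conditions: PPTS (0.2 equiv), MeCN/H2O (4:1), rt; then TEMPO (0.2 equiv), PhI(OAc)2, rt
Reagents that add atoms: water O
Why: The allylic mixed acetal should hydrolyse far faster than the dioxane ketal, and TEMPO/PhI(OAc)2 oxidation of the resulting lactol gives the conjugated lactone with no free alcohol present to compete.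

**Step 10**
Reactants: 22 protected lactone
Product: 23 (6S)-6-[(2S,4S,6R)-2,4,6-trihydroxypentadecyl]-5,6-dihydro-2H-pyran-2-one
Conditions: 48 % aq. HF/MeCN (1:9), 0 °C to rt
Reagents that add atoms: none
Why: Aqueous HF should cleave the silyl ether and hydrolyse the acetonide in one operation under acidic conditions that the δ-lactone tolerates, with no stereocentre affected.

**Compound list**

1 | (R)-epichlorohydrin | ClC[C@H]1CO1 | starting material
2 | octylmagnesium bromide | CCCCCCCC[Mg]Br | starting material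
3 | (R)-1-chloroundecan-2-ol | ClC[C@H](O)CCCCCCCCC | intermediate
4 | (R)-2-nonyloxirane | CCCCCCCCC[C@@H]1CO1 | intermediate
5 | vinylmagnesium bromide | C=C[Mg]Br | starting material
6 | (R)-1-chloropent-4-en-2-ol | ClC[C@H](O)CC=C | intermediate
7 | (R)-2-allyloxirane | C=CC[C@@H]1CO1 | intermediate
8 | 2-(tert-butyldimethylsilyl)-1,3-dithiane | CC(C)(C)[Si](C)(C)C1SCCCS1 | starting material
9 | 2-lithio-2-(tert-butyldimethylsilyl)-1,3-dithiane | [Li]C1([Si](C)(C)C(C)(C)C)SCCCS1 | intermediate
10 | lithium (2R)-1-[2-(tert-butyldimethylsilyl)-1,3-dithian-2-yl]undecan-2-olate | CCCCCCCCC[C@@H](O[Li])CC1([Si](C)(C)C(C)(C)C)SCCCS1 | intermediate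
11 | 2-lithio-2-[(2R)-2-(tert-butyldimethylsilyloxy)undecyl]-1,3-dithiane | CCCCCCCCC[C@@H](O[Si](C)(C)C(C)(C)C)CC1([Li])SCCCS1 | intermediate
12 | (2R)-1-{2-[(2R)-2-(tert-butyldimethylsilyloxy)undecyl]-1,3-dithian-2-yl}pent-4-en-2-ol | CCCCCCCCC[C@@H](O[Si](C)(C)C(C)(C)C)CC1(C[C@H](O)CC=C)SCCCS1 | intermediate
13 | (4R,8R)-8-(tert-butyldimethylsilyloxy)-4-hydroxyheptadec-1-en-6-one | CCCCCCCCC[C@@H](O[Si](C)(C)C(C)(C)C)CC(=O)C[C@H](O)CC=C | intermediate
14 | (4R,8R)-8-(tert-butyldimethylsilyloxy)-4-(diethylboranyloxy)heptadec-1-en-6-one (boron chelated by the ketone oxygen) | CCCCCCCCC[C@@H](O[Si](C)(C)C(C)(C)C)CC(=O)C[C@H](OB(CC)CC)CC=C | intermediate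
15 | (4R,6R,8R)-8-(tert-butyldimethylsilyloxy)heptadec-1-ene-4,6-diol | CCCCCCCCC[C@@H](O[Si](C)(C)C(C)(C)C)C[C@H](O)C[C@H](O)CC=C | intermediate
16 | (4R,6R)-4-allyl-6-[(2R)-2-(tert-butyldimethylsilyloxy)undecyl]-2,2-dimethyl-1,3-dioxane | CCCCCCCCC[C@@H](O[Si](C)(C)C(C)(C)C)C[C@H]1C[C@@H](CC=C)OC(C)(C)O1 | intermediate
17 | 3-({(4S,6R)-6-[(2R)-2-(tert-butyldimethylsilyloxy)undecyl]-2,2-dimethyl-1,3-dioxan-4-yl}methyl)-1,2,4-trioxolane (both epimers at the trioxolane carbon) | CCCCCCCCC[C@@H](O[Si](C)(C)C(C)(C)C)C[C@H]1C[C@@H](CC2OCOO2)OC(C)(C)O1 | intermediate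
18 | 2-{(4S,6R)-6-[(2R)-2-(tert-butyldimethylsilyloxy)undecyl]-2,2-dimethyl-1,3-dioxan-4-yl}acetaldehyde | CCCCCCCCC[C@@H](O[Si](C)(C)C(C)(C)C)C[C@H]1C[C@@H](CC=O)OC(C)(C)O1 | intermediate
19 | (E)-1-methoxybuta-1,3-diene | CO/C=C/C=C | starting material
20 | (2R,6S)-6-({(4R,6R)-6-[(2R)-2-(tert-butyldimethylsilyloxy)undecyl]-2,2-dimethyl-1,3-dioxan-4-yl}methyl)-2-methoxy-5,6-dihydro-2H-pyran (cis-2,6) | CCCCCCCCC[C@@H](O[Si](C)(C)C(C)(C)C)C[C@H]1C[C@@H](C[C@@H]2CC=C[C@H](OC)O2)OC(C)(C)O1 | intermediate
21 | (6S)-6-({(4R,6R)-6-[(2R)-2-(tert-butyldimethylsilyloxy)undecyl]-2,2-dimethyl-1,3-dioxan-4-yl}methyl)-5,6-dihydro-2H-pyran-2-ol (both anomers) | CCCCCCCCC[C@@H](O[Si](C)(C)C(C)(C)C)C[C@H]1C[C@@H](C[C@@H]2CC=CC(O)O2)OC(C)(C)O1 | intermediate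
22 | (6S)-6-({(4S,6R)-6-[(2R)-2-(tert-butyldimethylsilyloxy)undecyl]-2,2-dimethyl-1,3-dioxan-4-yl}methyl)-5,6-dihydro-2H-pyran-2-one | CCCCCCCCC[C@@H](O[Si](C)(C)C(C)(C)C)C[C@H]1C[C@@H](C[C@@H]2CC=CC(=O)O2)OC(C)(C)O1 | intermediate
23 | (6S)-6-[(2S,4S,6R)-2,4,6-trihydroxypentadecyl]-5,6-dihydro-2H-pyran-2-one | CCCCCCCCC[C@@H](O)C[C@H](O)C[C@H](O)C[C@@H]1CC=CC(=O)O1 | target

**Totals**

Total step count: 10. Longest linear sequence: 9 steps (steps 1, 3, 4, 5, 6, 7, 8, 9, 10).

**Steps most likely to fail**

Step 8. The risks are poor facial selectivity if the catalyst's preference and the resident β-stereocentre are mismatched, slow cycloaddition of the hindered β-alkoxy aldehyde, and β-elimination of the aldehyde on long exposure to the Lewis acid. The fallback sets out from aldehyde 18 and builds the ring in three stages. Reagent-controlled Brown allylation with (−)-B-allyldiisopinocampheylborane (from (+)-α-pinene; Et2O, −78 °C; then NaOH, H2O2) should give (2S)-1-{(4R,6R)-6-[(2R)-2-(tert-butyldimethylsilyloxy)undecyl]-2,2-dimethyl-1,3-dioxan-4-yl}pent-4-en-2-ol F1. Esterification with acryloyl chloride (Et3N, DMAP, CH2Cl2, 0 °C) should give the acrylate (2S)-1-{(4S,6R)-6-[(2R)-2-(tert-butyldimethylsilyloxy)undecyl]-2,2-dimethyl-1,3-dioxan-4-yl}pent-4-en-2-yl prop-2-enoate F2. Ring-closing metathesis with the second-generation Grubbs catalyst RuCl2(=CHPh)(PCy3)(H2IMes) (CH2Cl2, 40 °C) then closes C3=C4 and rejoins the route at lactone 22, so steps 8 and 9 are bypassed.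

Step 3. The risks are premature silyl migration with double alkylation by the first epoxide, incomplete second alkylation, and proton quench of the relayed anion. The fallback sets out from epoxide 4 and couples the two epoxides in separate operations. Lithiated 1,3-dithiane (n-BuLi, THF, −30 °C) opens 4 to give (2R)-1-(1,3-dithian-2-yl)undecan-2-ol F3. Silylation (TBSCl, imidazole, DMF) gives 2-[(2R)-2-(tert-butyldimethylsilyloxy)undecyl]-1,3-dithiane F4. A second lithiation (t-BuLi, THF/HMPA, −78 °C) and alkylation with epoxide 7 rejoins the route at 12.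

Step 9. The risks are loss of the acetonide or silyl ether during the acid hydrolysis followed by oxidation of the freed alcohols, and ring–chain equilibration of the lactol with isomerisation of the open enal. The fallback sets out from acetal 20 and avoids the hydrolysis stage by direct anomeric oxidation (mCPBA, BF3·OEt2, CH2Cl2, −20 °C). This exchanges methoxide for the peracid to give the anomeric peroxy ester (6S)-6-({(4R,6R)-6-[(2R)-2-(tert-butyldimethylsilyloxy)undecyl]-2,2-dimethyl-1,3-dioxan-4-yl}methyl)-5,6-dihydro-2H-pyran-2-yl 3-chloroperoxybenzoate F5, which fragments in the flask and rejoins the route at lactone 22.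

**Further compounds**

F1 | step 8 | (2S)-1-{(4R,6R)-6-[(2R)-2-(tert-butyldimethylsilyloxy)undecyl]-2,2-dimethyl-1,3-dioxan-4-yl}pent-4-en-2-ol | CCCCCCCCC[C@@H](O[Si](C)(C)C(C)(C)C)C[C@H]1C[C@@H](C[C@@H](O)CC=C)OC(C)(C)O1
F2 | step 8 | (2S)-1-{(4S,6R)-6-[(2R)-2-(tert-butyldimethylsilyloxy)undecyl]-2,2-dimethyl-1,3-dioxan-4-yl}pent-4-en-2-yl prop-2-enoate | CCCCCCCCC[C@@H](O[Si](C)(C)C(C)(C)C)C[C@H]1C[C@@H](C[C@@H](OC(=O)C=C)CC=C)OC(C)(C)O1
F3 | step 3 | (2R)-1-(1,3-dithian-2-yl)undecan-2-ol | CCCCCCCCC[C@@H](O)CC1SCCCS1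
F4 | step 3 | 2-[(2R)-2-(tert-butyldimethylsilyloxy)undecyl]-1,3-dithiane | CCCCCCCCC[C@@H](O[Si](C)(C)C(C)(C)C)CC1SCCCS1
F5 | step 9 | (6S)-6-({(4R,6R)-6-[(2R)-2-(tert-butyldimethylsilyloxy)undecyl]-2,2-dimethyl-1,3-dioxan-4-yl}methyl)-5,6-dihydro-2H-pyran-2-yl 3-chloroperoxybenzoate | CCCCCCCCC[C@@H](O[Si](C)(C)C(C)(C)C)C[C@H]1C[C@@H](C[C@@H]2CC=CC(OOC(=O)c3cccc(Cl)c3)O2)OC(C)(C)O1
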